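## Structural features

The target (25) is a bicyclo[3.2.1]octane-7,8-dione. A cyclopentane ring made of C1, C7, C6, C5 and C8 is spanned at C1 and C5 by the chain C2–C3–C4, so that C1–C2–C3–C4–C5–C8 is a chair cyclohexane and C8 is the one-carbon ketone bridge. Both bridgeheads are quaternary: C1 carries the isobutyryl group and adjoins the gem-dimethyl carbon C2, and C5 carries a prenyl group and adjoins C6. C6 is a fully substituted carbinol with its hydroxyl endo (towards C2–C3–C4) and the (Z)-4-hydroxy-4-methylpent-2-enoyl group exo (towards C8). The fourth stereocentre, C3, is a methine 1,3 to both bridgeheads whose prenyl group is equatorial, pointing away from the C6–C7 bridge; the configuration is 1R,3R,5S,6S. The fragile parts are C1 (bonded to three carbonyl carbons, so open to retro-Claisen cleavage), the tertiary alpha-hydroxy beta-diketone at C6 (ketol shift), the cis gamma-hydroxy enone (isomerisation, hemiketal closure, oxa-Michael addition) and the two prenyl alkenes. The real difficulty is the two pairs of adjacent fully substituted carbons, C1–C2 and C5–C6, together with placing the ketone on C7 and the carbinol on C6 and not the reverse. The key step exploits that ring C1–C7–C6–C5–C8 bears oxygen on C6, C7 and C8 and is bridged by three carbons whose middle one can be a carbonyl and whose C2 end is gem-dimethylated: a 3,4-dioxygenated cyclopentadienone plus a 1,1-dimethyl-2-oxyallyl cation.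

## Logic of the disconnections

25 ⇒ 24 ⇒ 23. The O–Si bonds on O6 and on the side-chain oxygen are cut last, and the cis C=C of 24 is taken back to the C≡C of 23. Neither hydroxyl can then add to the conjugated ketone while it is built, and the alkene geometry comes from a syn addition of hydrogen. The forward steps must stop the hydrogenation at the alkene and remove silicon without base.

23 ⇒ 22 ⇒ 16 + 20. The C6–C(acyl) bond is cut. C6 already carries its oxygen, so the carbon electrophile can enter from the exo face and leave the oxygen endo. A fully substituted stereocentre and a five-carbon branch disappear. The forward step needs enolate 21 to form only towards C6 and to react on carbon, then an oxidation that spares two alkenes and two silyl ethers.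

20 ⇒ 18 ⇒ 17. The formyl–alkyne bond and then the O–Si bond are cut, which reduces the side chain to a commercial alkynol. Only an acetylide formylation is required.

16 ⇒ 15. The O7–Si bond is restored, so the C7 ketone and C6–H of 16 become the C6=C7 enediol diether of 15. The double bond masks the acyloin through the reductive, radical and metathesis steps. By a count of 1,3-dicarbonyl contacts at C1 the C7 ketone is expected to be the less stable acyloin regioisomer, so it must be reached kinetically. Two different silyl groups allow this: the forward step must cleave the triethylsilyl enol ether and leave the tert-butyldimethylsilyl one.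

15 ⇒ 14 ⇒ 13 ⇒ 12 ⇒ 11. The prenyl C=C is shortened to allyl, the C3–C bond is cut, then the C3–O–C(S) bond, then the C3–H bond back to the C3 ketone. A carbon substituent that must be exo with H endo has to come from C–C bond formation on the exo face of a C3 radical, since any hydrogen delivery would come from that same face. The forward steps need a hydride reduction that touches only the C3 ketone and selects one enantiomer of racemic 11, a neutral thioacylation, an exo-selective allylation and a cross-metathesis.

11 ⇒ 8 + 9 (through 10). The C4–C5 and C1–C2 bonds are cut together, opening the seven-membered ring C1–C2–C3–C4–C5–C6–C7. One ring, two C–C bonds and both quaternary bridgeheads disappear and an achiral monocycle remains. The forward step needs 8 to act as an electron-rich diene towards 10 with CH2 to C5 and CMe2 to C1, closing in the (4+3) and not the (3+2) mode, with both silyl groups kept. Both partners are achiral, so the absolute configuration is settled afterwards.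

8 ⇒ 6 (through 7). The two O–Si bonds are cut in turn. The demand is that the first silylation picks the enol oxygen next to the prenyl-bearing carbon, so that the more robust group ends on O6 and the more labile one on O7.

6 ⇒ 4 + 5. The two ring bonds from the oxalyl carbons to C4 and C6 of 4 are cut. This is a double Claisen condensation, driven by the doubly enolised product.

4 ⇒ 1 + 2 (through 3). The C6–C7 bond of 4 is cut. The forward step needs alkylation at the terminal methyl carbon of the dianion and not at the central carbon.

## Other disconnections considered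

Alternative 1: The cut removes the C1–C7 bond and moves the ynoyl group from C6 back to C7, giving cyclohexanone A1 with a vicinal tricarbonyl chain on C5. In the forward step Et3N enolises the beta-diketone at C1, C1 adds to the middle carbonyl of the chain, and the tertiary alkoxide shifts the ynoyl group to the neighbouring ketone carbon to give A2.
- In its favour: the five-membered ring, the C6 carbinol and the whole acyl chain arrive in one operation, and A2 needs only semi-hydrogenation and desilylation. Both events are known reaction types (aldol closure, acyloin shift), which is better than the chosen plan. C3 is already present in A1, so absolute configuration can come from one early stereocentre without a resolution, which is also better.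
- Against it here: A1 combines a vicinal tricarbonyl with an ynone, and both add amines and water readily. The hindered C1 must attack next to the gem-dimethyl carbon. The ketol shift puts a third carbonyl on C1, so its direction is not clearly downhill. The C6 configuration depends on which face the acyl group occupies before the shift.
- Comparison: on structure the two plans are equal in delivering O6 at the right oxidation level. On step economy A1 needs a long synthesis of a cyclohexanone with two quaternary centres, whereas 8 is three steps from commercial materials.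

Alternative 2: The cut removes C4–C5 and the C3–allyl bond, giving the bromo dione A3 with a 2-methylbut-3-en-2-yl group on C1. In the forward step (Bu3Sn)2 and light abstract bromine, the C5 radical closes 6-endo on the terminal alkene carbon, and the C3 radical is trapped by allyl phenyl sulfone to give A4.
- In its favour: alpha-keto radicals with the carbonyl inside the forming ring are known to prefer 6-endo closure, and radicals tolerate congestion. C3 is functionalised in the ring-forming step, which saves the reduction, thioacylation and separate allylation of the chosen plan; this is better step economy at C3. The way C3 is set (exo trapping of a C3 radical) is the same in both plans, so they are equal there.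
- Against it here: A4 has no oxygen on C6. The oxygen must be introduced before the acyl carbon to end up endo, which costs a hydroxylation, a protection and enolisation at a hindered C–H. The quaternary stereocentre C1 of A3 is hard to set in one absolute sense, so a resolution is needed as in the chosen plan. Regioselective bromination at C5 and competing 5-exo closure are open points.
- Comparison: the chosen plan carries O6 and O7 in from the diene and is shorter overall, but it leans on a cycloaddition without precedent, where this alternative leans on a known radical manifold.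

Alternative 3: The cut re-inserts one carbon between C5 and C6, giving the 3-diazo bicyclo[3.3.1]nonane-2,4,9-trione A5. In the forward step irradiation in aqueous dioxane causes a Wolff rearrangement with migration of C5; hydration and decarboxylation of the ketene give A6.
- In its favour: the bicyclononanetrione class has well-developed chemistry, all ring stereocentres are in place before the contraction, and the Wolff contraction of 2-diazo-1,3-diones is a known reaction type. On precedent this is better than the chosen plan.
- Against it here: either bridgehead can migrate, and the choice decides whether the ketone ends on C7 or C6; nothing in A5 controls it. The carbene sits near two prenyl alkenes. A ring is built only to lose a carbon. A6, like A4, lacks the C6 oxygen and needs the same extra steps.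
- Comparison: on the C6 problem it is equal to alternative 2 and worse than the chosen plan; on step economy it is the longest of the four.

Key step: step 4

Remarks on the chemistry:
- 6 is drawn as the triketone although it is expected to be enolised.
- 8 is drawn as the dienone although its triethylsilyl group can shift to the acyl oxygen.
- 11 is racemic and is drawn as the enantiomer that step 5 selects.
- The oxyallyl species is generated with Et3N and LiClO4 in ether and not in a fluorinated alcohol, because both silyl groups of 8 are vinylogous silyl esters that a protic medium could strip.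

## Steps

Step 1
Reactants: 1 5-methylhexane-2,4-dione; 2 prenyl bromide (1-bromo-3-methylbut-2-ene)
Product: 4 2,9-dimethyldec-8-ene-3,5-dione, via dilithium dianion 3 (not isolated)
Conditions: LiN(i-Pr)2 (2.2 equiv), THF, −78 to 0 °C; then 2, −78 to 0 °C; aq. NH4Cl
Reagents that add atoms: none
Why: Dianion alkylation of a beta-diketone: the second deprotonation takes place at the terminal methyl group and not at the isopropyl methine, and the less stabilised terminal carbanion is the one alkylated by the allylic bromide.

Step 2
Reactants: 4 2,9-dimethyldec-8-ene-3,5-dione; 5 diethyl oxalate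
Product: 6 3-isobutyryl-5-(3-methylbut-2-enyl)cyclopentane-1,2,4-trione
Conditions: NaOEt (2.2 equiv), EtOH, reflux; then aq. HCl
Reagents that add atoms: none
Why: Double Claisen condensation: C4 and C6 of 4, the two carbons flanking its C5 carbonyl, acylate the two ester carbons of oxalate and close the five-membered ring. Acylation at the isopropyl methine cannot be driven by enolisation, so the doubly enolised trione is the thermodynamic sink.

Step 3
Reactants: 6 3-isobutyryl-5-(3-methylbut-2-enyl)cyclopentane-1,2,4-trione
Product: 8 4-(tert-butyldimethylsilyloxy)-2-isobutyryl-5-(3-methylbut-2-enyl)-3-(triethylsilyloxy)cyclopenta-2,4-dien-1-one, via mono-TBS enol ether 7 (not isolated)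
Conditions: TBSCl (1.0 equiv), imidazole (1.05 equiv), CH2Cl2, 0 °C to rt; then Et3N (1.5 equiv), TESOTf (1.1 equiv), −78 °C; pentane, filtration under Ar, used at once
Reagents that add atoms: tert-butyldimethylsilyl chloride, CC(C)(C)[Si](C)(C)Cl; triethylsilyl trifluoromethanesulfonate, CC[Si](CC)(CC)OS(=O)(=O)C(F)(F)F
Why: Stepwise O-silylation of the two enols: under equilibrating conditions the more acidic triketone enol should keep its hydrogen in the chelate, so TBSCl goes to the non-chelated enol oxygen next to the prenyl-bearing carbon, and the triflate then caps the triketone enol oxygen. This puts the robust group on the future O6 and the labile one on the future O7. No stereocentre is formed.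

Step 4
Reactants: 8 4-(tert-butyldimethylsilyloxy)-2-isobutyryl-5-(3-methylbut-2-enyl)-3-(triethylsilyloxy)cyclopenta-2,4-dien-1-one; 9 3-bromo-3-methylbutan-2-one
Product: 11 rac-(1R,5S)-6-(tert-butyldimethylsilyloxy)-1-isobutyryl-2,2-dimethyl-5-(3-methylbut-2-enyl)-7-(triethylsilyloxy)bicyclo[3.2.1]oct-6-ene-3,8-dione, via oxyallyl zwitterion 10 (not isolated)
Conditions: 9 (3 equiv, slow addition), Et3N (3 equiv), LiClO4 (3 M in Et2O), 0 °C to rt
Reagents that add atoms: none
Why: Proposed new method: Et3N enolises 9 at its methyl group and lithium-assisted loss of bromide gives 10, which is taken up by the 2,3-dioxygenated diene of 8. The prenyl-bearing terminus, the more nucleophilic alpha-carbon of a vinylogous silyl ester, bonds to the unhindered CH2 end of 10 (C4–C5), and the silyloxy-stabilised allyl cation is closed at the acyl-bearing terminus by the CMe2 end of the enolate (C1–C2), in one asynchronous event or in two steps. The closest known reaction type is the (4+3) cycloaddition of oxyallyl cations with cyclopentadienes, furans and fulvenes under these Et3N/LiClO4 conditions; a cyclopentadienone has not served as the four-carbon partner. One ring is closed, the seven-membered ring C1–C2–C3–C4–C5–C6–C7, by (4+3) annulation across the diene held s-cis in the five-membered ring, suprafacial on both partners, which also creates the cyclohexanone C1–C2–C3–C4–C5–C8. C1 and C5 are the only new stereocentres; their relative configuration is fixed by the bridge, and because 8 and 10 are achiral 11 forms as the racemate that step 5 resolves. Regioselectivity (CH2 to C5, CMe2 to C1) should follow from the nucleophilicity difference of the two diene termini and the steric difference of the two ends of 10. Periselectivity for (4+3) over (3+2) closure on the oxocarbenium carbon or oxygen is favoured by the weakly electrophilic lithium oxyallyl and by the loss of the dienone's destabilised 4π system when both termini become sp3. The silyl shift from O3 to the acyl oxygen, which would remove the diene, is reversible, so material should drain through the dienone form.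

Step 5
Reactants: 11 rac-(1R,5S)-6-(tert-butyldimethylsilyloxy)-1-isobutyryl-2,2-dimethyl-5-(3-methylbut-2-enyl)-7-(triethylsilyloxy)bicyclo[3.2.1]oct-6-ene-3,8-dione
Product: 12 (1R,3S,5S)-6-(tert-butyldimethylsilyloxy)-3-hydroxy-1-isobutyryl-2,2-dimethyl-5-(3-methylbut-2-enyl)-7-(triethylsilyloxy)bicyclo[3.2.1]oct-6-en-8-one
Conditions: (R)-Me-CBS oxazaborolidine (0.3 equiv), catecholborane (0.6 equiv), toluene, −78 to −40 °C, stopped near half conversion; MeOH; chromatography
Reagents that add atoms: none
Why: Corey–Bakshi–Shibata reduction used as a kinetic resolution. With quaternary C2 as the large flank and C4H2 as the small one, the (R)-catalyst is predicted to deliver hydride to the exo face of the (1R,5S) enantiomer, which is also the face the substrate prefers, giving the endo (axial) alcohol. The mirror-image ketone is mismatched and should stay behind or give the separable C3-epimeric alcohol. The C8 ketone (two quaternary neighbours) and the isobutyryl ketone are more hindered, and catecholborane spares the prenyl alkene.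

Step 6
Reactants: 12 (1R,3S,5S)-6-(tert-butyldimethylsilyloxy)-3-hydroxy-1-isobutyryl-2,2-dimethyl-5-(3-methylbut-2-enyl)-7-(triethylsilyloxy)bicyclo[3.2.1]oct-6-en-8-one
Product: 13 O-[(1R,3S,5S)-6-(tert-butyldimethylsilyloxy)-1-isobutyryl-2,2-dimethyl-5-(3-methylbut-2-enyl)-8-oxo-7-(triethylsilyloxy)bicyclo[3.2.1]oct-6-en-3-yl] O-phenyl carbonothioate
Conditions: PhOC(S)Cl (1.5 equiv), DMAP, pyridine, CH2Cl2, 0 °C to rt
Reagents that add atoms: O-phenyl chlorothionoformate, S=C(Cl)Oc1ccccc1
Why: Thioacylation of a secondary alcohol to a Barton–McCombie-type radical precursor. The neutral acyl-transfer conditions avoid a free alkoxide under the C6=C7 bridge that could take a silyl group from the enediol diether.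

Step 7
Reactants: 13 O-[(1R,3S,5S)-6-(tert-butyldimethylsilyloxy)-1-isobutyryl-2,2-dimethyl-5-(3-methylbut-2-enyl)-8-oxo-7-(triethylsilyloxy)bicyclo[3.2.1]oct-6-en-3-yl] O-phenyl carbonothioate
Product: 14 (1R,3R,5S)-3-allyl-6-(tert-butyldimethylsilyloxy)-1-isobutyryl-2,2-dimethyl-5-(3-methylbut-2-enyl)-7-(triethylsilyloxy)bicyclo[3.2.1]oct-6-en-8-one
Conditions: Bu3SnCH2CH=CH2 (5 equiv), AIBN (0.2 equiv), PhH, 80 °C
Reagents that add atoms: allyltributylstannane, C=CC[Sn](CCCC)(CCCC)CCCC
Why: Keck radical allylation: the stannyl radical adds to the thiocarbonyl, C3–O scission gives the secondary C3 radical, and allyl transfer takes place on the exo face, away from the C6=C7 bridge and its silyloxy groups. The allyl group therefore ends equatorial with H endo, as in the target. Closure of the C3 radical onto the C5 prenyl group is excluded because it would need a diaxial two-atom bridge.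

Step 8
Reactants: 14 (1R,3R,5S)-3-allyl-6-(tert-butyldimethylsilyloxy)-1-isobutyryl-2,2-dimethyl-5-(3-methylbut-2-enyl)-7-(triethylsilyloxy)bicyclo[3.2.1]oct-6-en-8-one
Product: 15 (1R,3R,5S)-6-(tert-butyldimethylsilyloxy)-1-isobutyryl-2,2-dimethyl-3,5-bis(3-methylbut-2-enyl)-7-(triethylsilyloxy)bicyclo[3.2.1]oct-6-en-8-one
Conditions: RuCl2(=CHPh)(H2IMes)(PCy3) (second-generation Grubbs catalyst, 5 mol %), 2-methylbut-2-ene (excess), CH2Cl2, 40 °C
Reagents that add atoms: 2-methylbut-2-ene, CC=C(C)C
Why: Olefin cross-metathesis turns the terminal alkene into the trisubstituted prenyl alkene. The existing prenyl group only undergoes degenerate exchange and the tetrasubstituted enediol diether is inert.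

Step 9
Reactants: 15 (1R,3R,5S)-6-(tert-butyldimethylsilyloxy)-1-isobutyryl-2,2-dimethyl-3,5-bis(3-methylbut-2-enyl)-7-(triethylsilyloxy)bicyclo[3.2.1]oct-6-en-8-one
Product: 16 (1R,3R,5S,6R)-6-(tert-butyldimethylsilyloxy)-1-isobutyryl-2,2-dimethyl-3,5-bis(3-methylbut-2-enyl)bicyclo[3.2.1]octane-7,8-dione
Conditions: Bu4NF (1.05 equiv), AcOH (1.5 equiv), THF, −78 to −40 °C
Reagents that add atoms: none
Why: Chemoselective fluoride cleavage of a silyl enol ether: the triethylsilyl group is attacked far faster than the tert-butyldimethylsilyl one, so only the O7 enolate forms. The acetic acid buffer protonates it on C6 from the exo face before silyl migration, fixing the ketone at C7 and the silyloxy group endo on C6.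

Step 10
Reactants: 17 2-methylbut-3-yn-2-ol
Product: 18 triethyl[(2-methylbut-3-yn-2-yl)oxy]silane
Conditions: TESCl, imidazole, DMF, rt
Reagents that add atoms: chlorotriethylsilane, CC[Si](Cl)(CC)CC
Why: Silylation of a tertiary propargylic alcohol; the triethylsilyl ether survives base and oxidation and comes off with the last step.

Step 11
Reactants: 18 triethyl[(2-methylbut-3-yn-2-yl)oxy]silane
Product: 20 4-methyl-4-(triethylsilyloxy)pent-2-ynal, via lithium acetylide 19 (not isolated)
Conditions: n-BuLi, THF, −78 °C; DMF, −78 to 0 °C; aq. NH4Cl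
Reagents that add atoms: N,N-dimethylformamide, CN(C)C=O
Why: Formylation of a lithium acetylide with DMF; the hemiaminal salt releases the ynal only on aqueous quench.

Step 12
Reactants: 16 (1R,3R,5S,6R)-6-(tert-butyldimethylsilyloxy)-1-isobutyryl-2,2-dimethyl-3,5-bis(3-methylbut-2-enyl)bicyclo[3.2.1]octane-7,8-dione; 20 4-methyl-4-(triethylsilyloxy)pent-2-ynal
Product: 22 (1R,3R,5S,6S)-6-(tert-butyldimethylsilyloxy)-6-[1-hydroxy-4-methyl-4-(triethylsilyloxy)pent-2-ynyl]-1-isobutyryl-2,2-dimethyl-3,5-bis(3-methylbut-2-enyl)bicyclo[3.2.1]octane-7,8-dione (carbinol epimers), via lithium enolate 21 (not isolated)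
Conditions: LiN(i-Pr)2 (1.1 equiv), THF, −78 °C; then 20; AcOH, −78 °C
Reagents that add atoms: none
Why: Aldol addition of a lithium enolate: the exo C6–H is the only accessible enolisable position (the isobutyryl methine is shielded by the bridgehead), and lithium held between O7 and the isobutyryl oxygen should keep the silyl group on O6. The small ynal adds on the exo face, on the side of the C8 bridge, so C6 gets its carbon substituent exo and its oxygen endo. The carbinol centre forms as a mixture and is removed in step 13.

Step 13
Reactants: 22 (1R,3R,5S,6S)-6-(tert-butyldimethylsilyloxy)-6-[1-hydroxy-4-methyl-4-(triethylsilyloxy)pent-2-ynyl]-1-isobutyryl-2,2-dimethyl-3,5-bis(3-methylbut-2-enyl)bicyclo[3.2.1]octane-7,8-dione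
Product: 23 (1R,3R,5S,6S)-6-(tert-butyldimethylsilyloxy)-1-isobutyryl-2,2-dimethyl-6-[4-methyl-4-(triethylsilyloxy)pent-2-ynoyl]-3,5-bis(3-methylbut-2-enyl)bicyclo[3.2.1]octane-7,8-dione
Conditions: Dess–Martin periodinane, NaHCO3, CH2Cl2, 0 °C to rt
Reagents that add atoms: none
Why: Dess–Martin oxidation of a propargylic alcohol to the ynone under buffered, non-basic conditions. C6 is quaternary, so the new 1,3-diketone cannot enolise or epimerise.

Step 14
Reactants: 23 (1R,3R,5S,6S)-6-(tert-butyldimethylsilyloxy)-1-isobutyryl-2,2-dimethyl-6-[4-methyl-4-(triethylsilyloxy)pent-2-ynoyl]-3,5-bis(3-methylbut-2-enyl)bicyclo[3.2.1]octane-7,8-dione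
Product: 24 (1R,3R,5S,6S)-6-(tert-butyldimethylsilyloxy)-1-isobutyryl-2,2-dimethyl-6-[(Z)-4-methyl-4-(triethylsilyloxy)pent-2-enoyl]-3,5-bis(3-methylbut-2-enyl)bicyclo[3.2.1]octane-7,8-dione
Conditions: H2 (1 atm), Pd/CaCO3 poisoned with Pb(OAc)2 (Lindlar catalyst), quinoline, EtOAc, 0 °C
Reagents that add atoms: none
Why: Lindlar semi-hydrogenation: syn delivery of hydrogen to the alkyne gives the cis enone, and the trisubstituted prenyl alkenes are not reduced by the poisoned catalyst. Both hydroxyls are still silylated, so neither can add to the ynone or the enone.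

Step 15
Reactants: 24 (1R,3R,5S,6S)-6-(tert-butyldimethylsilyloxy)-1-isobutyryl-2,2-dimethyl-6-[(Z)-4-methyl-4-(triethylsilyloxy)pent-2-enoyl]-3,5-bis(3-methylbut-2-enyl)bicyclo[3.2.1]octane-7,8-dione
Product: 25 (1R,3R,5S,6S)-6-hydroxy-6-[(Z)-4-hydroxy-4-methylpent-2-enoyl]-1-isobutyryl-2,2-dimethyl-3,5-bis(3-methylbut-2-enyl)bicyclo[3.2.1]octane-7,8-dione (CNP0190794.1)
Conditions: HF·pyridine, pyridine, THF, 0 °C to rt (polyethylene vessel)
Reagents that add atoms: none
Why: Fluoride cleavage of both silyl ethers in a weakly acidic medium, which avoids the retro-Claisen and ketol-shift pathways that basic fluoride would open. The C6 silyl ether is tertiary but flanked by two carbonyl groups, which should make it labile enough.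

## Compound list

1 | 5-methylhexane-2,4-dione | CC(C)C(=O)CC(C)=O | starting material
2 | prenyl bromide (1-bromo-3-methylbut-2-ene) | CC(C)=CCBr | starting material
3 | dilithium 5-methylhexane-2,4-dione-1,3-diide | [Li+].[Li+].[CH2-]C(=O)[CH-]C(=O)C(C)C | intermediate
4 | 2,9-dimethyldec-8-ene-3,5-dione | CC(C)C(=O)CC(=O)CCC=C(C)C | intermediate
5 | diethyl oxalate | CCOC(=O)C(=O)OCC | starting material
6 | 3-isobutyryl-5-(3-methylbut-2-enyl)cyclopentane-1,2,4-trione (enolised) | CC(C)C(=O)C1C(=O)C(=O)C(CC=C(C)C)C1=O | intermediate
7 | 4-(tert-butyldimethylsilyloxy)-2-(1-hydroxy-2-methylpropylidene)-5-(3-methylbut-2-enyl)cyclopent-4-ene-1,3-dione | CC(C)C(O)=C1C(=O)C(O[Si](C)(C)C(C)(C)C)=C(CC=C(C)C)C1=O | intermediate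
8 | 4-(tert-butyldimethylsilyloxy)-2-isobutyryl-5-(3-methylbut-2-enyl)-3-(triethylsilyloxy)cyclopenta-2,4-dien-1-one | CC(C)C(=O)C1=C(O[Si](CC)(CC)CC)C(O[Si](C)(C)C(C)(C)C)=C(CC=C(C)C)C1=O | intermediate
9 | 3-bromo-3-methylbutan-2-one | CC(=O)C(C)(C)Br | starting material
10 | 1,1-dimethyl-2-oxidoallyl cation (oxyallyl zwitterion) | C=C([O-])[C+](C)C | intermediate
11 | rac-(1R,5S)-6-(tert-butyldimethylsilyloxy)-1-isobutyryl-2,2-dimethyl-5-(3-methylbut-2-enyl)-7-(triethylsilyloxy)bicyclo[3.2.1]oct-6-ene-3,8-dione (racemate; enantiomer carried forward is drawn) | O=C1C[C@]2(CC=C(C)C)C(=O)[C@@](C(=O)C(C)C)(C(O[Si](CC)(CC)CC)=C2O[Si](C)(C)C(C)(C)C)C1(C)C | intermediate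
12 | (1R,3S,5S)-6-(tert-butyldimethylsilyloxy)-3-hydroxy-1-isobutyryl-2,2-dimethyl-5-(3-methylbut-2-enyl)-7-(triethylsilyloxy)bicyclo[3.2.1]oct-6-en-8-one (3-OH endo) | O[C@H]1C[C@]2(CC=C(C)C)C(=O)[C@@](C(=O)C(C)C)(C(O[Si](CC)(CC)CC)=C2O[Si](C)(C)C(C)(C)C)C1(C)C | intermediate
13 | O-[(1R,3S,5S)-6-(tert-butyldimethylsilyloxy)-1-isobutyryl-2,2-dimethyl-5-(3-methylbut-2-enyl)-8-oxo-7-(triethylsilyloxy)bicyclo[3.2.1]oct-6-en-3-yl] O-phenyl carbonothioate | S=C(Oc1ccccc1)O[C@H]1C[C@]2(CC=C(C)C)C(=O)[C@@](C(=O)C(C)C)(C(O[Si](CC)(CC)CC)=C2O[Si](C)(C)C(C)(C)C)C1(C)C | intermediate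
14 | (1R,3R,5S)-3-allyl-6-(tert-butyldimethylsilyloxy)-1-isobutyryl-2,2-dimethyl-5-(3-methylbut-2-enyl)-7-(triethylsilyloxy)bicyclo[3.2.1]oct-6-en-8-one (3-allyl exo) | C=CC[C@@H]1C[C@]2(CC=C(C)C)C(=O)[C@@](C(=O)C(C)C)(C(O[Si](CC)(CC)CC)=C2O[Si](C)(C)C(C)(C)C)C1(C)C | intermediate
15 | (1R,3R,5S)-6-(tert-butyldimethylsilyloxy)-1-isobutyryl-2,2-dimethyl-3,5-bis(3-methylbut-2-enyl)-7-(triethylsilyloxy)bicyclo[3.2.1]oct-6-en-8-one | CC(C)=CC[C@@H]1C[C@]2(CC=C(C)C)C(=O)[C@@](C(=O)C(C)C)(C(O[Si](CC)(CC)CC)=C2O[Si](C)(C)C(C)(C)C)C1(C)C | intermediate
16 | (1R,3R,5S,6R)-6-(tert-butyldimethylsilyloxy)-1-isobutyryl-2,2-dimethyl-3,5-bis(3-methylbut-2-enyl)bicyclo[3.2.1]octane-7,8-dione (6-silyloxy endo) | CC(C)=CC[C@@H]1C[C@]2(CC=C(C)C)C(=O)[C@@](C(=O)C(C)C)(C(=O)[C@@H]2O[Si](C)(C)C(C)(C)C)C1(C)C | intermediate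
17 | 2-methylbut-3-yn-2-ol | C#CC(C)(C)O | starting material
18 | triethyl[(2-methylbut-3-yn-2-yl)oxy]silane | C#CC(C)(C)O[Si](CC)(CC)CC | intermediate
19 | lithium 3-methyl-3-(triethylsilyloxy)but-1-yn-1-ide | [Li+].[C-]#CC(C)(C)O[Si](CC)(CC)CC | intermediate
20 | 4-methyl-4-(triethylsilyloxy)pent-2-ynal | O=CC#CC(C)(C)O[Si](CC)(CC)CC | intermediate
21 | lithium (1R,3R,5S)-6-(tert-butyldimethylsilyloxy)-1-isobutyryl-2,2-dimethyl-3,5-bis(3-methylbut-2-enyl)-8-oxobicyclo[3.2.1]oct-6-en-7-olate | CC(C)=CC[C@@H]1C[C@]2(CC=C(C)C)C(=O)[C@@](C(=O)C(C)C)(C([O-])=C2O[Si](C)(C)C(C)(C)C)C1(C)C.[Li+] | intermediate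
22 | (1R,3R,5S,6S)-6-(tert-butyldimethylsilyloxy)-6-[1-hydroxy-4-methyl-4-(triethylsilyloxy)pent-2-ynyl]-1-isobutyryl-2,2-dimethyl-3,5-bis(3-methylbut-2-enyl)bicyclo[3.2.1]octane-7,8-dione (carbinol epimers) | CC(C)=CC[C@@H]1C[C@]2(CC=C(C)C)C(=O)[C@@](C(=O)C(C)C)(C(=O)[C@@]2(O[Si](C)(C)C(C)(C)C)C(O)C#CC(C)(C)O[Si](CC)(CC)CC)C1(C)C | intermediate
23 | (1R,3R,5S,6S)-6-(tert-butyldimethylsilyloxy)-1-isobutyryl-2,2-dimethyl-6-[4-methyl-4-(triethylsilyloxy)pent-2-ynoyl]-3,5-bis(3-methylbut-2-enyl)bicyclo[3.2.1]octane-7,8-dione | CC(C)=CC[C@@H]1C[C@]2(CC=C(C)C)C(=O)[C@@](C(=O)C(C)C)(C(=O)[C@@]2(O[Si](C)(C)C(C)(C)C)C(=O)C#CC(C)(C)O[Si](CC)(CC)CC)C1(C)C | intermediate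
24 | (1R,3R,5S,6S)-6-(tert-butyldimethylsilyloxy)-1-isobutyryl-2,2-dimethyl-6-[(Z)-4-methyl-4-(triethylsilyloxy)pent-2-enoyl]-3,5-bis(3-methylbut-2-enyl)bicyclo[3.2.1]octane-7,8-dione | CC(C)=CC[C@@H]1C[C@]2(CC=C(C)C)C(=O)[C@@](C(=O)C(C)C)(C(=O)[C@@]2(O[Si](C)(C)C(C)(C)C)C(=O)/C=C\C(C)(C)O[Si](CC)(CC)CC)C1(C)C | intermediate
25 | (1R,3R,5S,6S)-6-hydroxy-6-[(Z)-4-hydroxy-4-methylpent-2-enoyl]-1-isobutyryl-2,2-dimethyl-3,5-bis(3-methylbut-2-enyl)bicyclo[3.2.1]octane-7,8-dione (CNP0190794.1) | CC(C)=CC[C@@H]1C[C@]2(CC=C(C)C)C(=O)[C@@](C(=O)C(C)C)(C(=O)[C@@]2(O)C(=O)/C=C\C(C)(C)O)C1(C)C | target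

## Step count and least certain steps

Total step count: 15. Longest linear sequence: 13 steps (steps 1–9 and 12–15); steps 10 and 11 make aldehyde 20.

Step 4 (key step, the one step beyond known chemistry).
- What may go wrong: after the first C–C bond the enolate may close on the oxocarbenium carbon or oxygen, a (3+2) pathway; a new bond between two fully substituted carbons at an acyl-deactivated terminus is slow. The oxyallyl species may be lost by elimination of HBr from 9, the dienone may dimerise, or the triethylsilyl group may settle on the acyl oxygen and remove the diene.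
- Fallback: it sets out from 7 and comes back at racemic 11, making the same two bonds one at a time by known reaction types.
  - The free triketone enol of 7 is O-alkylated with 3-methylbut-2-en-1-ol (PPh3, diisopropyl azodicarboxylate), and Claisen rearrangement on warming gives 4-(tert-butyldimethylsilyloxy)-2-isobutyryl-2-(2-methylbut-3-en-2-yl)-5-(3-methylbut-2-enyl)cyclopent-4-ene-1,3-dione F1 (C1–C2 bond).
  - Wacker oxidation of the terminal alkene (PdCl2, CuCl, O2, aqueous DMF), which also frees the vinylogous acid, gives 4-hydroxy-2-isobutyryl-2-(2-methyl-3-oxobutan-2-yl)-5-(3-methylbut-2-enyl)cyclopent-4-ene-1,3-dione F2.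
  - Intramolecular oxidative enolate coupling of its dianion (LiN(SiMe3)2, then I2) forms the C4–C5 bond and gives racemic 1-isobutyryl-2,2-dimethyl-5-(3-methylbut-2-enyl)bicyclo[3.2.1]octane-3,6,7,8-tetraone F3.
  - Reductive silylation of the 6,7-dione with Zn and TBSCl, then TESCl, returns to 11. The bulkier chloride is expected to take the less hindered O6, with O7 held on zinc by the isobutyryl oxygen.
  - The fallback is longer and its last step needs proof of regiochemistry.

Step 3.
- What may go wrong: silylation at the wrong enol oxygen, or exchange of the two silyl groups between the oxygens, which would erase the later distinction between O6 and O7; hydrolysis of the vinylogous silyl esters on handling.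
- Fallback: it sets out from 6 and comes back at 7. Exhaustive silylation (TBSOTf, Et3N) gives 3,4-bis(tert-butyldimethylsilyloxy)-2-isobutyryl-5-(3-methylbut-2-enyl)cyclopenta-2,4-dien-1-one F4. Its silyl group on the triketone enol oxygen is far more labile and is removed selectively by one equivalent of methanol, giving 7, which is then capped with TESOTf as in step 3.

Step 12.
- What may go wrong: slow addition at the congested tetrasubstituted enolate with reversal of the aldol on warming; migration of the silyl group from O6 to O7 in the enolate, which would move the reacting carbon to C7; attack of the new alkoxide on the C8 ketone followed by retro-Claisen ring opening.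
- Fallback: it sets out from 16 and comes back at 25. Enolate 21 is added to the lactone carbonyl of commercial 5,5-dimethylfuran-2(5H)-one, a known addition of lithium enolates to lactones. The ring of the lactone holds the alkene cis, so work-up gives (1R,3R,5S,6S)-6-(tert-butyldimethylsilyloxy)-6-[(Z)-4-hydroxy-4-methylpent-2-enoyl]-1-isobutyryl-2,2-dimethyl-3,5-bis(3-methylbut-2-enyl)bicyclo[3.2.1]octane-7,8-dione F5 (in equilibrium with its cyclic hemiketal). HF·pyridine then gives 25. This route needs neither 20 nor the oxidation and hydrogenation steps.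

Step 5.
- What may go wrong: insufficient rate difference between the two enantiomers if the substrate's own exo preference overrides the catalyst in the mismatched case, leaving 12 with low enantiomeric purity; slow reduction of the hindered ketone.
- Fallback: it sets out from 11 and comes back at 12 and makes no new compound. Racemic 11 is separated by preparative chromatography on a chiral stationary phase, and the (1R,5S) enantiomer is reduced under substrate control with LiBH(s-Bu)3 (exo attack) to 12.

Step 14.
- What may go wrong: over-reduction of the electron-poor alkyne, or cis-to-trans isomerisation of the strained cis enone on the catalyst or in the pyridine-containing medium of step 15.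
- Fallback: it sets out from 23 and comes back at 25 with the order of the last two operations reversed, so the cis alkene is formed last and never meets fluoride or pyridine. HF·pyridine first gives (1R,3R,5S,6S)-6-hydroxy-6-(4-hydroxy-4-methylpent-2-ynoyl)-1-isobutyryl-2,2-dimethyl-3,5-bis(3-methylbut-2-enyl)bicyclo[3.2.1]octane-7,8-dione F6, which is semi-hydrogenated over the Lindlar catalyst to 25. The risk moved to F6 is cyclisation of the free C6 hydroxyl onto the ynone.

## Further compounds

F1 | step 4 | 4-(tert-butyldimethylsilyloxy)-2-isobutyryl-2-(2-methylbut-3-en-2-yl)-5-(3-methylbut-2-enyl)cyclopent-4-ene-1,3-dione (racemic) | C=CC(C)(C)C1(C(=O)C(C)C)C(=O)C(O[Si](C)(C)C(C)(C)C)=C(CC=C(C)C)C1=O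
F2 | step 4 | 4-hydroxy-2-isobutyryl-2-(2-methyl-3-oxobutan-2-yl)-5-(3-methylbut-2-enyl)cyclopent-4-ene-1,3-dione (racemic) | CC(=O)C(C)(C)C1(C(=O)C(C)C)C(=O)C(O)=C(CC=C(C)C)C1=O
F3 | step 4 | 1-isobutyryl-2,2-dimethyl-5-(3-methylbut-2-enyl)bicyclo[3.2.1]octane-3,6,7,8-tetraone (racemic; one enantiomer drawn) | O=C1C[C@]2(CC=C(C)C)C(=O)[C@@](C(=O)C(C)C)(C(=O)C2=O)C1(C)C
F4 | step 3 | 3,4-bis(tert-butyldimethylsilyloxy)-2-isobutyryl-5-(3-methylbut-2-enyl)cyclopenta-2,4-dien-1-one | CC(C)C(=O)C1=C(O[Si](C)(C)C(C)(C)C)C(O[Si](C)(C)C(C)(C)C)=C(CC=C(C)C)C1=O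
F5 | step 12 | (1R,3R,5S,6S)-6-(tert-butyldimethylsilyloxy)-6-[(Z)-4-hydroxy-4-methylpent-2-enoyl]-1-isobutyryl-2,2-dimethyl-3,5-bis(3-methylbut-2-enyl)bicyclo[3.2.1]octane-7,8-dione | CC(C)=CC[C@@H]1C[C@]2(CC=C(C)C)C(=O)[C@@](C(=O)C(C)C)(C(=O)[C@@]2(O[Si](C)(C)C(C)(C)C)C(=O)/C=C\C(C)(C)O)C1(C)C
F0 | step 5 | none | none
F6 | step 14 | (1R,3R,5S,6S)-6-hydroxy-6-(4-hydroxy-4-methylpent-2-ynoyl)-1-isobutyryl-2,2-dimethyl-3,5-bis(3-methylbut-2-enyl)bicyclo[3.2.1]octane-7,8-dione | CC(C)=CC[C@@H]1C[C@]2(CC=C(C)C)C(=O)[C@@](C(=O)C(C)C)(C(=O)[C@@]2(O)C(=O)C#CC(C)(C)O)C1(C)C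
A1 | alternative 1 | 2-isobutyryl-3,3-dimethyl-6-[6-methyl-2,3-dioxo-6-(triethylsilyloxy)hept-4-ynoyl]-4,6-bis(3-methylbut-2-enyl)cyclohexan-1-one (C4 and C6 configured as C3 and C5 of the target) | CC(C)=CC[C@@H]1C[C@@](CC=C(C)C)(C(=O)C(=O)C(=O)C#CC(C)(C)O[Si](CC)(CC)CC)C(=O)C(C(=O)C(C)C)C1(C)C
A2 | alternative 1 | (1R,3R,5S,6S)-6-hydroxy-1-isobutyryl-2,2-dimethyl-6-[4-methyl-4-(triethylsilyloxy)pent-2-ynoyl]-3,5-bis(3-methylbut-2-enyl)bicyclo[3.2.1]octane-7,8-dione | CC(C)=CC[C@@H]1C[C@]2(CC=C(C)C)C(=O)[C@@](C(=O)C(C)C)(C(=O)[C@@]2(O)C(=O)C#CC(C)(C)O[Si](CC)(CC)CC)C1(C)C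
A3 | alternative 2 | 4-bromo-2-isobutyryl-2-(2-methylbut-3-en-2-yl)-4-(3-methylbut-2-enyl)cyclopentane-1,3-dione (C2 configured as C1 of the target; C4 either) | C=CC(C)(C)[C@]1(C(=O)C(C)C)C(=O)CC(Br)(CC=C(C)C)C1=O
A4 | alternative 2 | (1R,3R,5S)-3-allyl-1-isobutyryl-2,2-dimethyl-5-(3-methylbut-2-enyl)bicyclo[3.2.1]octane-7,8-dione | C=CC[C@@H]1C[C@]2(CC=C(C)C)C(=O)[C@@](C(=O)C(C)C)(C(=O)C2)C1(C)C
A5 | alternative 3 | 3-diazo-1-isobutyryl-8,8-dimethyl-5,7-bis(3-methylbut-2-enyl)bicyclo[3.3.1]nonane-2,4,9-trione (configured as A6) | CC(C)=CC[C@@H]1C[C@]2(CC=C(C)C)C(=O)[C@@](C(=O)C(C)C)(C(=O)C(=[N+]=[N-])C2=O)C1(C)C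
A6 | alternative 3 | (1R,3R,5S)-1-isobutyryl-2,2-dimethyl-3,5-bis(3-methylbut-2-enyl)bicyclo[3.2.1]octane-7,8-dione | CC(C)=CC[C@@H]1C[C@]2(CC=C(C)C)C(=O)[C@@](C(=O)C(C)C)(C(=O)C2)C1(C)C
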